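**Plan**

- Numbering: chain C1 (carbinol) to C14; ring A carbons 1 (bears C14), 3 (OH) and 5 (ether O); ring B carbons 1 (ether O), 2 and 6 (OH) and 4 (bears C1).
- Enabling feature: C1 is a secondary carbinol between the unhindered ring B carbon 4 (hydrogen on ring B carbons 3 and 5) and the unbranched methylene C2. The 22-membered ring can therefore be opened at the bond from ring B carbon 4 to C1, giving an aryl iodide and a C1 aldehyde held on one diaryl ether.
- Cuts, in retrosynthetic order: ring B carbon 4 to C1 (ring closure), ring A carbon 5 to the ether oxygen (diaryl ether), C14 to ring A carbon 1 (alkyl–aryl coupling), C9–C10 (acetylide alkylation); the hydroxyl at ring B carbon 1 and the iodine at ring B carbon 4 are put onto resorcinol.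
- Forward order: the C1–C9 alkynol and the C10–C14 bromide are joined, the chain is coupled to ring A, the alkyne is reduced, the ring A boronic acid is joined to the ring B iodophenol, the chain end is oxidised, and the only ring is closed in the last step but one.
- Stereochemistry: C1 (R) is set during ring closure by a chiral oxazoline–sulfonamide ligand on chromium; the Z geometry of C8=C9 comes from syn semihydrogenation of the C8≡C9 alkyne.

Key step: step 13

Assumption: the sense of induction of the ligand with an aryl nucleophile is not established, so the (S)-valinol-derived ligand is written and taken to deliver 1R; if a trial addition shows the opposite sense, its (R) antipode is used in the same way.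

**Route**

Step 1
Reactants: 1 resorcinol
Product: 2 1,3-bis(methoxymethoxy)benzene
Conditions: NaH, MOMCl, DMF, 0 °C → rt
Reagents that add atoms: chloromethyl methyl ether (MOMCl), COCCl
Why: Williamson-type O-alkylation of the bis-phenoxide by the reactive α-chloro ether should give the bis-acetal, whose two oxygens later direct lithiation to the carbon between them.

Step 2
Reactants: 2 1,3-bis(methoxymethoxy)benzene
Product: 5 2,6-bis(methoxymethoxy)phenol, via ring B aryllithium 3 (not isolated), via dimethyl arylboronate 4 (not isolated)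
Conditions: n-BuLi, THF, 0 °C; B(OMe)3, −78 °C → rt; 30% aq H2O2, 0 °C → rt
Reagents that add atoms: hydrogen peroxide, OO
Why: Directed ortho-metalation takes place at the carbon flanked by both OMOM groups, the aryllithium is borylated, and basic peroxide oxidation moves the aryl group from boron to oxygen, which should install the hydroxyl at ring B carbon 1 with the acetals untouched.

Step 3
Reactants: 5 2,6-bis(methoxymethoxy)phenol
Product: 6 4-iodo-2,6-bis(methoxymethoxy)phenol
Conditions: NIS, MeCN, 0 °C, dark
Reagents that add atoms: N-iodosuccinimide (NIS), O=C1CCC(=O)N1I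
Why: Electrophilic aromatic iodination should go para to the free hydroxyl, the strongest donor whose two ortho positions are blocked, which places iodine at ring B carbon 4 under acid-free conditions that spare the acetals.

Step 4
Reactants: 7 3-bromo-5-iodophenol
Product: 8 1-bromo-3-iodo-5-(methoxymethoxy)benzene
Conditions: NaH, MOMCl, DMF, 0 °C → rt
Reagents that add atoms: chloromethyl methyl ether (MOMCl), COCCl
Why: Williamson-type O-alkylation of the phenoxide masks the oxygen on ring A carbon 3 as an acetal that tolerates the palladium, organolithium, copper and chromium steps that follow.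

Step 5
Reactants: 9 non-8-yn-1-ol
Product: 10 tert-butyl(dimethyl)(non-8-yn-1-yloxy)silane
Conditions: TBSCl, imidazole, DMF, rt
Reagents that add atoms: tert-butyldimethylsilyl chloride (TBSCl), CC(C)(C)[Si](C)(C)Cl
Why: Imidazole-promoted silylation of the primary alcohol removes the only acidic O–H before the acetylide, aryllithium and copper steps.

Step 6
Reactants: 10 tert-butyl(dimethyl)(non-8-yn-1-yloxy)silane; 11 5-bromopent-1-ene
Product: 13 tert-butyl(dimethyl)(tetradec-13-en-8-yn-1-yloxy)silane, via lithium acetylide 12 (not isolated)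
Conditions: n-BuLi, THF, −78 °C; DMPU, 11, −78 °C → rt
Reagents that add atoms: none
Why: SN2 alkylation of the lithium acetylide by the primary bromide in a dipolar cosolvent forms the C9–C10 bond and leaves the terminal alkene as the handle for the next step.

Step 7
Reactants: 13 tert-butyl(dimethyl)(tetradec-13-en-8-yn-1-yloxy)silane; 8 1-bromo-3-iodo-5-(methoxymethoxy)benzene
Product: 15 {[14-(3-bromo-5-(methoxymethoxy)phenyl)tetradec-8-yn-1-yl]oxy}(tert-butyl)dimethylsilane, via B-alkyl-9-BBN 14 (not isolated)
Conditions: 9-BBN, THF, 0 °C → rt; then 8 (1.2 equiv), Pd(dppf)Cl2 (5 mol %), aq K3PO4, DMF, rt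
Reagents that add atoms: none
Why: 9-BBN hydroborates the terminal alkene at C14 far faster than the internal alkyne, and the B-alkyl Suzuki–Miyaura coupling should occur only at the C–I bond of 8 because zerovalent palladium inserts into it much faster than into C–Br at room temperature, which forms the bond between C14 and ring A carbon 1.

Step 8
Reactants: 15 {[14-(3-bromo-5-(methoxymethoxy)phenyl)tetradec-8-yn-1-yl]oxy}(tert-butyl)dimethylsilane
Product: 16 {[(8Z)-14-(3-bromo-5-(methoxymethoxy)phenyl)tetradec-8-en-1-yl]oxy}(tert-butyl)dimethylsilane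
Conditions: H2 (1 atm), Pd/CaCO3 poisoned with Pb(OAc)2, quinoline, EtOAc, rt
Reagents that add atoms: none
Why: Lindlar semihydrogenation delivers both hydrogens to the same face of the C8≡C9 alkyne on the poisoned palladium surface, which should give the Z alkene and stop there while the aryl bromide, the acetal and the silyl ether are left alone.

Step 9
Reactants: 16 {[(8Z)-14-(3-bromo-5-(methoxymethoxy)phenyl)tetradec-8-en-1-yl]oxy}(tert-butyl)dimethylsilane
Product: 19 [3-{(6Z)-14-[(tert-butyldimethylsilyl)oxy]tetradec-6-en-1-yl}-5-(methoxymethoxy)phenyl]boronic acid, via ring A aryllithium 17 (not isolated), via lithium aryltriisopropoxyborate 18 (not isolated)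
Conditions: n-BuLi, THF, −78 °C; B(OiPr)3, −78 → 0 °C; aq NH4Cl
Reagents that add atoms: triisopropyl borate, CC(C)OB(OC(C)C)OC(C)C; water, O
Why: Bromine–lithium exchange at −78 °C outruns lithiation ortho to the OMOM group, the aryllithium is captured by the borate, and mild hydrolysis of the ate complex should give the boronic acid at ring A carbon 5 (lithiation–borylation).

Step 10
Reactants: 19 [3-{(6Z)-14-[(tert-butyldimethylsilyl)oxy]tetradec-6-en-1-yl}-5-(methoxymethoxy)phenyl]boronic acid; 6 4-iodo-2,6-bis(methoxymethoxy)phenol
Product: 20 tert-butyl{[(8Z)-14-{3-[4-iodo-2,6-bis(methoxymethoxy)phenoxy]-5-(methoxymethoxy)phenyl}tetradec-8-en-1-yl]oxy}dimethylsilane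
Conditions: Cu(OAc)2 (1.5 equiv), Et3N, powdered 4 Å molecular sieves, CH2Cl2, air, rt; 6 in 1.5-fold excess
Reagents that add atoms: none
Why: In the Chan–Lam coupling the arylboronic acid transmetalates to divalent copper, the phenoxide of 6 binds, and C–O reductive elimination joins ring A carbon 5 to the ether oxygen at room temperature, conditions under which a di-ortho-substituted phenol is a competent partner and the C–I bond on ring B is not activated.

Step 11
Reactants: 20 tert-butyl{[(8Z)-14-{3-[4-iodo-2,6-bis(methoxymethoxy)phenoxy]-5-(methoxymethoxy)phenyl}tetradec-8-en-1-yl]oxy}dimethylsilane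
Product: 21 (8Z)-14-{3-[4-iodo-2,6-bis(methoxymethoxy)phenoxy]-5-(methoxymethoxy)phenyl}tetradec-8-en-1-ol
Conditions: TBAF, THF, 0 °C → rt
Reagents that add atoms: none
Why: Fluoride-driven cleavage of the Si–O bond frees the primary alcohol, and the acetals, the aryl iodide and the alkene are inert to fluoride.

Step 12
Reactants: 21 (8Z)-14-{3-[4-iodo-2,6-bis(methoxymethoxy)phenoxy]-5-(methoxymethoxy)phenyl}tetradec-8-en-1-ol
Product: 22 (8Z)-14-{3-[4-iodo-2,6-bis(methoxymethoxy)phenoxy]-5-(methoxymethoxy)phenyl}tetradec-8-enal
Conditions: Dess–Martin periodinane, CH2Cl2, 0 °C → rt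
Reagents that add atoms: none
Why: Dess–Martin oxidation takes the primary alcohol to the aldehyde without over-oxidation under near-neutral conditions that leave the Z alkene, the aryl iodide and the MOM acetals intact.

Step 13
Reactants: 22 (8Z)-14-{3-[4-iodo-2,6-bis(methoxymethoxy)phenoxy]-5-(methoxymethoxy)phenyl}tetradec-8-enal
Product: 25 tris-MOM macrocyclic (1R,8Z)-carbinol (22-membered ring; three phenolic OMOM groups; free OH at C1), via arylchromium complex 23 (not isolated), via chromium alkoxide 24 (not isolated)
Conditions: CrCl2 (4 equiv), (S)-N-[2-(4-isopropyl-4,5-dihydrooxazol-2-yl)-6-methylphenyl]methanesulfonamide (4.4 equiv), Et3N (4.4 equiv), MeCN, rt, 1 h; NiCl2(2,9-dimethyl-1,10-phenanthroline) (0.1 equiv), LiCl; 22 by syringe pump over 12 h (final 2 mM), rt; then H2O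
Reagents that add atoms: none
Why: Proposed new method: divalent chromium reduces NiCl2 to zerovalent nickel, which inserts into the C–I bond at ring B carbon 4, the aryl group passes to trivalent chromium bound to the deprotonated oxazoline–sulfonamide ligand (23), and this arylchromium adds to the C1 aldehyde through a closed chromium-centred transition state to give alkoxide 24, two CrCl2 being used per bond formed. The closest known reaction types are the nickel/chromium-mediated (Nozaki–Hiyama–Kishi) macrocyclisation of ω-iodo aldehydes and the oxazoline–sulfonamide-controlled asymmetric addition of alkenyl iodides to aldehydes, whereas an enantioselective ring closure with an aryl iodide has not been shown. The 22-membered ring closes by intramolecular 1,2-addition of the ring B arylchromium to the tethered aldehyde, with oligomerisation held back by slow addition to millimolar concentration. C1 is the only new stereocentre and its R configuration is dictated solely by the chiral ligand on chromium, because 22 carries no stereocentre of its own. The step needs chemoselectivity for the C–I bond and survival of the enolisable aldehyde: the first is secured because the iodide at the unhindered ring B carbon 4 (hydrogen on both neighbouring carbons) is the only site nickel can enter, the second because the non-basic arylchromium is generated in the presence of the aldehyde, and the MOM acetals and the Z alkene are inert to both metals.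

Step 14
Reactants: 25 tris-MOM macrocyclic (1R,8Z)-carbinol
Product: 27 CNP0316989.2 (22-membered (1R,8Z) macrocyclic tetraol), via tetrakis(trimethylsilyl) ether 26 (not isolated)
Conditions: TMSOTf (8 equiv), 2,2'-bipyridyl (12 equiv), MeCN, 0 °C → rt; then H2O, rt
Reagents that add atoms: none
Why: The silyl triflate–bipyridyl pair activates each aromatic MOM acetal so that the aryloxy group leaves as its trimethylsilyl ether while the methoxymethyl unit is held as a bipyridinium salt, and water then hydrolyses all O–Si bonds, so the three phenols should be freed in a non-protic, base-buffered medium in which the benzylic C1–O bond is not expected to ionise and the R configuration and the Z alkene are kept.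

**Compound list**

1 | resorcinol | Oc1cccc(O)c1 | starting material
2 | 1,3-bis(methoxymethoxy)benzene | COCOc1cccc(OCOC)c1 | intermediate
3 | [2,6-bis(methoxymethoxy)phenyl]lithium | [Li]c1c(OCOC)cccc1OCOC | intermediate
4 | dimethyl [2,6-bis(methoxymethoxy)phenyl]boronate | COB(OC)c1c(OCOC)cccc1OCOC | intermediate
5 | 2,6-bis(methoxymethoxy)phenol | COCOc1cccc(OCOC)c1O | intermediate
6 | 4-iodo-2,6-bis(methoxymethoxy)phenol | COCOc1cc(I)cc(OCOC)c1O | intermediate
7 | 3-bromo-5-iodophenol | Oc1cc(Br)cc(I)c1 | starting material
8 | 1-bromo-3-iodo-5-(methoxymethoxy)benzene | COCOc1cc(Br)cc(I)c1 | intermediate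
9 | non-8-yn-1-ol | OCCCCCCCC#C | starting material
10 | tert-butyl(dimethyl)(non-8-yn-1-yloxy)silane | C#CCCCCCCCO[Si](C)(C)C(C)(C)C | intermediate
11 | 5-bromopent-1-ene | C=CCCCBr | starting material
12 | [9-(tert-butyldimethylsilyloxy)non-1-yn-1-yl]lithium | [Li]C#CCCCCCCCO[Si](C)(C)C(C)(C)C | intermediate
13 | tert-butyl(dimethyl)(tetradec-13-en-8-yn-1-yloxy)silane | C=CCCCC#CCCCCCCCO[Si](C)(C)C(C)(C)C | intermediate
14 | 9-[14-(tert-butyldimethylsilyloxy)tetradec-6-yn-1-yl]-9-borabicyclo[3.3.1]nonane | CC(C)(C)[Si](C)(C)OCCCCCCCC#CCCCCCB1C2CCCC1CCC2 | intermediate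
15 | {[14-(3-bromo-5-(methoxymethoxy)phenyl)tetradec-8-yn-1-yl]oxy}(tert-butyl)dimethylsilane | CC(C)(C)[Si](C)(C)OCCCCCCCC#CCCCCCc1cc(Br)cc(OCOC)c1 | intermediate
16 | {[(8Z)-14-(3-bromo-5-(methoxymethoxy)phenyl)tetradec-8-en-1-yl]oxy}(tert-butyl)dimethylsilane | CC(C)(C)[Si](C)(C)OCCCCCCC/C=C\CCCCCc1cc(Br)cc(OCOC)c1 | intermediate
17 | [3-{(6Z)-14-[(tert-butyldimethylsilyl)oxy]tetradec-6-en-1-yl}-5-(methoxymethoxy)phenyl]lithium | CC(C)(C)[Si](C)(C)OCCCCCCC/C=C\CCCCCc1cc([Li])cc(OCOC)c1 | intermediate
18 | lithium [3-{(6Z)-14-[(tert-butyldimethylsilyl)oxy]tetradec-6-en-1-yl}-5-(methoxymethoxy)phenyl]tri(propan-2-yloxy)borate | [Li+].CC(C)O[B-](OC(C)C)(OC(C)C)c1cc(CCCCC/C=C\CCCCCCCO[Si](C)(C)C(C)(C)C)cc(OCOC)c1 | intermediate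
19 | [3-{(6Z)-14-[(tert-butyldimethylsilyl)oxy]tetradec-6-en-1-yl}-5-(methoxymethoxy)phenyl]boronic acid | OB(O)c1cc(CCCCC/C=C\CCCCCCCO[Si](C)(C)C(C)(C)C)cc(OCOC)c1 | intermediate
20 | tert-butyl{[(8Z)-14-{3-[4-iodo-2,6-bis(methoxymethoxy)phenoxy]-5-(methoxymethoxy)phenyl}tetradec-8-en-1-yl]oxy}dimethylsilane | CC(C)(C)[Si](C)(C)OCCCCCCC/C=C\CCCCCc1cc(OCOC)cc(c1)Oc1c(OCOC)cc(I)cc1OCOC | intermediate
21 | (8Z)-14-{3-[4-iodo-2,6-bis(methoxymethoxy)phenoxy]-5-(methoxymethoxy)phenyl}tetradec-8-en-1-ol | OCCCCCCC/C=C\CCCCCc1cc(OCOC)cc(c1)Oc1c(OCOC)cc(I)cc1OCOC | intermediate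
22 | (8Z)-14-{3-[4-iodo-2,6-bis(methoxymethoxy)phenoxy]-5-(methoxymethoxy)phenyl}tetradec-8-enal (iodo aldehyde, precursor of the key step) | O=CCCCCCC/C=C\CCCCCc1cc(OCOC)cc(c1)Oc1c(OCOC)cc(I)cc1OCOC | intermediate
23 | ring B arylchromium chloride of 22 (chromium in place of iodine) carrying the (S)-sulfonamidato ligand on trivalent chromium (oxazoline N–Cr contact not drawn) | O=CCCCCCC/C=C\CCCCCc1cc(OCOC)cc(c1)Oc1c(OCOC)cc(cc1OCOC)[Cr](Cl)N(c1c(C)cccc1C1=N[C@@H](C(C)C)CO1)S(C)(=O)=O | intermediate
24 | chromium alkoxide of the macrocyclic (1R)-carbinol, trivalent chromium with chloride and the (S)-sulfonamidato ligand | COCOc1cc2cc(c1)Oc1c(OCOC)cc(cc1OCOC)[C@H](O[Cr](Cl)N(c1c(C)cccc1C1=N[C@@H](C(C)C)CO1)S(C)(=O)=O)CCCCCC/C=C\CCCCC2 | intermediate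
25 | macrocyclic (1R,8Z)-carbinol with MOM ethers on the three phenolic oxygens (product of the key step) | COCOc1cc2cc(c1)Oc1c(OCOC)cc(cc1OCOC)[C@H](O)CCCCCC/C=C\CCCCC2 | intermediate
26 | macrocyclic (1R,8Z)-tetrakis(trimethylsilyl) ether (OTMS on the three phenolic oxygens and on the C1 oxygen) | C[Si](C)(C)Oc1cc2cc(c1)Oc1c(O[Si](C)(C)C)cc(cc1O[Si](C)(C)C)[C@H](O[Si](C)(C)C)CCCCCC/C=C\CCCCC2 | intermediate
27 | CNP0316989.2, macrocyclic (1R,8Z)-tetraol (three phenolic OH groups and the C1 carbinol) | Oc1cc2cc(c1)Oc1c(O)cc(cc1O)[C@H](O)CCCCCC/C=C\CCCCC2 | target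

**Step count**

Total steps: 14. Longest linear sequence: 10 steps (steps 5 to 14, from non-8-yn-1-ol). The ring B branch (steps 1 to 3) and the ring A step 4 converge at steps 10 and 7.

**Steps most likely to fail**

1. Step 13 (ring closure). The aryl group may pass too slowly from nickel to the ligand-bound chromium, so that at millimolar concentration reduction or pinacol coupling of the aldehyde and oligomerisation take over, or the addition may show poor facial selectivity. The fallback uses known chemistry and sets the stereocentre by ketone reduction instead of during the C–C bond formation. It sets out from aldehyde 22, which is closed without chiral ligand under the usual nickel/chromium conditions for ω-iodo aldehydes (CrCl2 in excess, NiCl2 cat, DMSO, rt, high dilution) to the racemic macrocyclic carbinol F1. Dess–Martin oxidation should then give the macrocyclic aryl ketone F2. Corey–Bakshi–Shibata reduction ((S)-2-methyl-CBS-oxazaborolidine, BH3·SMe2, THF, −20 °C), in which the aryl ring acts as the large group, should give the 1R alcohol and so returns to the route at 25.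

2. Step 10 (Chan–Lam coupling). Binding of the di-ortho-substituted phenoxide to copper may be slow, so that oxidation to the phenol, protodeboronation and homocoupling use up the boronic acid. The fallback sets out from bromide 16 and the iodine-free phenol 5, which are joined by an Ullmann ether synthesis (CuI, picolinic acid, K3PO4, DMSO, 90 °C) to the iodine-free diaryl ether F3. Iridium-catalysed C–H borylation ([Ir(OMe)(cod)]2, 4,4'-di-tert-butyl-2,2'-bipyridine, B2pin2, THF, 80 °C) should occur only at ring B carbon 4, the single aromatic C–H of either ring without an ortho substituent, to give the ring B pinacol boronate F4. Copper-mediated iododeboronation (CuI, 1,10-phenanthroline, KI, MeOH/H2O, air, 80 °C) should convert it into iodide 20, where the route is rejoined.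

3. Step 14 (deprotection). The silyl triflate may ionise the benzylic C1–O bond, which has a para aryloxy donor; this would erode the configuration at C1 or cause elimination toward C2. The two flanked acetals on ring B may also be cleaved incompletely. The fallback sets out from 25, which is oxidised (Dess–Martin periodinane, CH2Cl2, rt) to the macrocyclic aryl ketone F2. With no carbinol left to ionise, the three MOM ethers can be removed by ordinary acid (HCl, MeOH/THF, 40 °C) to give the triphenol ketone F5. Noyori asymmetric transfer hydrogenation (RuCl[(R,R)-TsDPEN](p-cymene), HCO2H/Et3N, rt), which reduces only the C=O group, should give the 1R carbinol and so arrives at target 27.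

**Further compounds**

F1 | step 13 | racemic macrocyclic (8Z)-carbinol with MOM ethers on the three phenolic oxygens | COCOc1cc2cc(c1)Oc1c(OCOC)cc(cc1OCOC)C(O)CCCCCC/C=C\CCCCC2
F2 | step 13 | macrocyclic (8Z) aryl ketone (C1 carbonyl) with MOM ethers on the three phenolic oxygens | COCOc1cc2cc(c1)Oc1c(OCOC)cc(cc1OCOC)C(=O)CCCCCC/C=C\CCCCC2
F3 | step 10 | tert-butyl{[(8Z)-14-{3-[2,6-bis(methoxymethoxy)phenoxy]-5-(methoxymethoxy)phenyl}tetradec-8-en-1-yl]oxy}dimethylsilane | CC(C)(C)[Si](C)(C)OCCCCCCC/C=C\CCCCCc1cc(OCOC)cc(c1)Oc1c(OCOC)cccc1OCOC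
F4 | step 10 | pinacol boronate of F3 at ring B carbon 4 | CC(C)(C)[Si](C)(C)OCCCCCCC/C=C\CCCCCc1cc(OCOC)cc(c1)Oc1c(OCOC)cc(cc1OCOC)B1OC(C)(C)C(C)(C)O1
F5 | step 14 | macrocyclic (8Z) triphenol ketone (C1 carbonyl; three free phenolic OH groups) | Oc1cc2cc(c1)Oc1c(O)cc(cc1O)C(=O)CCCCCC/C=C\CCCCC2
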